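**Plan**

- Retrosynthesis: the C3–CHO bond is cut first (formylation of an electron-rich benzofuran), then the two bonds at C2, namely C2–C1' to ring B and O1–C2 of the furan ring; protecting groups on the side-chain alcohol and the ring B catechol come off last.
- Enabling feature: C2 of the benzofuran carries both the ring oxygen O1 and C1' of ring B. It therefore maps onto the CBr2 carbon of a 2-(2,2-dibromovinyl)phenol, whose two bromine atoms are replaced in turn by the phenol oxygen and by an arylboronic acid.
- Ring A: dihydroconiferyl alcohol is formylated at its only free ortho position, diacetylated, converted into the gem-dibromoalkene, and the phenol is released.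
- Ring B: 5-bromo-2-hydroxy-3-methoxybenzaldehyde is turned into the catechol by Dakin oxidation (no selective demethylation needed), then into the dibenzyl ether and the boronic acid.
- The furan ring is the only ring that is built (one-pot C–O closure, then Suzuki–Miyaura coupling); C3 formylation, acetate methanolysis and debenzylation complete the synthesis.
- Stereochemistry: the target has no stereocentre and no stereogenic double bond, so nothing has to be set or preserved.

Key step: step 8

**Route**

Step 1
Reactants: 1 dihydroconiferyl alcohol, 4-(3-hydroxypropyl)-2-methoxyphenol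
Product: 3 2-hydroxy-5-(3-hydroxypropyl)-3-methoxybenzaldehyde, via trifluoroacetate ester 2 (not isolated)
Conditions: hexamethylenetetramine (2 equiv), TFA, reflux; 2 M HCl, rt; then NaHCO3, MeOH/H2O, rt
Reagents that add atoms: hexamethylenetetramine C1N2CN3CN1CN(C2)C3; water O
Why: Duff reaction, in which the iminium ion from protonated hexamethylenetetramine attacks the only free position ortho to the phenol (the para position carries the side chain), a hydride shift and hydrolysis deliver the aldehyde, and the primary alcohol, masked in the flask as its trifluoroacetate, is released by the bicarbonate treatment.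

Step 2
Reactants: 3 2-hydroxy-5-(3-hydroxypropyl)-3-methoxybenzaldehyde
Product: 4 3-(4-acetoxy-3-formyl-5-methoxyphenyl)propyl acetate
Conditions: Ac2O, pyridine, DMAP (cat.), CH2Cl2, 0 °C to rt
Reagents that add atoms: acetic anhydride CC(=O)OC(C)=O
Why: DMAP-catalysed O-acetylation of both hydroxyl groups, which keeps the primary alcohol out of Appel bromination and the phenol out of side reactions in the next step, and later shields the side-chain oxygen from POCl3.

Step 3
Reactants: 4 3-(4-acetoxy-3-formyl-5-methoxyphenyl)propyl acetate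
Product: 5 3-[4-acetoxy-3-(2,2-dibromoethenyl)-5-methoxyphenyl]propyl acetate
Conditions: CBr4, PPh3, CH2Cl2, 0 °C
Reagents that add atoms: carbon tetrabromide BrC(Br)(Br)Br
Why: Ramirez gem-dibromoolefination (first stage of the Corey–Fuchs sequence), a Wittig reaction of the ylide formed from CBr4 and PPh3 with the aryl aldehyde, to which both esters are inert.

Step 4
Reactants: 5 3-[4-acetoxy-3-(2,2-dibromoethenyl)-5-methoxyphenyl]propyl acetate
Product: 6 3-[3-(2,2-dibromoethenyl)-4-hydroxy-5-methoxyphenyl]propyl acetate
Conditions: pyrrolidine (1.1 equiv), CH2Cl2, 0 °C to rt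
Reagents that add atoms: none
Why: Chemoselective aminolysis, since an aryl acetate (phenoxide leaving group) is a far better acyl donor than a primary alkyl acetate, and the mild base-free conditions avoid dehydrobromination of the dibromoalkene.

Step 5
Reactants: 7 5-bromo-2-hydroxy-3-methoxybenzaldehyde
Product: 8 5-bromo-3-methoxybenzene-1,2-diol
Conditions: H2O2 (30% aq.), NaOH (1 equiv), H2O, N2, 0 to 40 °C; then 1 M HCl
Reagents that add atoms: hydrogen peroxide OO
Why: Dakin oxidation, in which hydroperoxide adds to the ortho-hydroxybenzaldehyde and migration of the electron-rich aryl group to oxygen followed by hydrolysis replaces the formyl group by a hydroxyl group, fixing the catechol next to the methoxy group unambiguously.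

Step 6
Reactants: 8 5-bromo-3-methoxybenzene-1,2-diol
Product: 9 1,2-bis(benzyloxy)-5-bromo-3-methoxybenzene
Conditions: BnBr, K2CO3, DMF, N2, 60 °C
Reagents that add atoms: benzyl bromide BrCc1ccccc1
Why: Williamson etherification of both phenols, giving benzyl ethers that tolerate n-BuLi at −78 °C, the basic coupling and POCl3, and can be cleaved at the end without touching the methyl ethers.

Step 7
Reactants: 9 1,2-bis(benzyloxy)-5-bromo-3-methoxybenzene
Product: 11 [3,4-bis(benzyloxy)-5-methoxyphenyl]boronic acid, via aryllithium 10 (not isolated)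
Conditions: n-BuLi, THF, −78 °C; B(OiPr)3, −78 °C to rt; 1 M HCl work-up
Reagents that add atoms: triisopropyl borate CC(C)OB(OC(C)C)OC(C)C; water O
Why: Lithiation–borylation, in which bromine–lithium exchange at −78 °C outruns benzylic or ortho deprotonation and the aryllithium is trapped by the borate ester, with acidic hydrolysis giving the boronic acid.

Step 8
Reactants: 6 3-[3-(2,2-dibromoethenyl)-4-hydroxy-5-methoxyphenyl]propyl acetate; 11 [3,4-bis(benzyloxy)-5-methoxyphenyl]boronic acid
Product: 13 3-[2-[3,4-bis(benzyloxy)-5-methoxyphenyl]-7-methoxy-1-benzofuran-5-yl]propyl acetate, via 2-bromobenzofuran 12 (not isolated)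
Conditions: CuI (5 mol %), K3PO4 (3 equiv), THF, 80 °C; then 11 (1.3 equiv), Pd(PPh3)4 (5 mol %), H2O (5 equiv), 80 °C
Reagents that add atoms: none
Why: K3PO4 forms the phenoxide, monovalent copper (CuI) binds it and adds oxidatively to the C–Br bond lying cis to ring A, the only one the oxygen can reach, and C–O reductive elimination gives 2-bromobenzofuran 12; zerovalent palladium from Pd(PPh3)4 then inserts into the remaining C2–Br bond, the boronate of 11 transmetallates, and reductive elimination from divalent palladium forms C2–C1'. The closest known reactions are the CuI-catalysed Ullmann-type cyclisation of 2-(gem-dibromovinyl)phenols to 2-bromobenzofurans and one-pot carbon–heteroatom coupling/Suzuki–Miyaura sequences of gem-dibromoolefins. The furan ring closes by O1–C2 bond formation in a formal 5-endo-trig mode, which the metal-mediated pathway makes feasible. No stereocentre is created. The step needs exactly one aryl group at C2: palladium and 11 are added only after the dibromide has been consumed, so a single C–Br bond is left to couple, and the intramolecular O-vinylation is in any case faster than an intermolecular event. The primary acetate is protected from hydrolysis by limiting water to a few equivalents.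

Step 9
Reactants: 13 3-[2-[3,4-bis(benzyloxy)-5-methoxyphenyl]-7-methoxy-1-benzofuran-5-yl]propyl acetate
Product: 14 3-[2-[3,4-bis(benzyloxy)-5-methoxyphenyl]-3-formyl-7-methoxy-1-benzofuran-5-yl]propyl acetate
Conditions: POCl3, DMF, 0 to 50 °C; H2O work-up
Reagents that add atoms: N,N-dimethylformamide CN(C)C=O; water O
Why: Vilsmeier–Haack formylation, directed to C3 because it is the β-carbon of an enol ether conjugated to both electron-rich arenes and so more nucleophilic than C4, C6 or the hindered C2'/C6' positions of ring B, while the acetate keeps the side-chain oxygen from being chlorinated or formylated.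

Step 10
Reactants: 14 3-[2-[3,4-bis(benzyloxy)-5-methoxyphenyl]-3-formyl-7-methoxy-1-benzofuran-5-yl]propyl acetate
Product: 15 2-[3,4-bis(benzyloxy)-5-methoxyphenyl]-5-(3-hydroxypropyl)-7-methoxy-1-benzofuran-3-carbaldehyde
Conditions: K2CO3 (0.2 equiv), MeOH, rt
Reagents that add atoms: none
Why: Zemplén-type base-catalysed transesterification of the primary acetate to methyl acetate, to which the non-enolisable aryl aldehyde and the benzyl ethers are inert.

Step 11
Reactants: 15 2-[3,4-bis(benzyloxy)-5-methoxyphenyl]-5-(3-hydroxypropyl)-7-methoxy-1-benzofuran-3-carbaldehyde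
Product: 16 Mururin C, 2-(3,4-dihydroxy-5-methoxyphenyl)-5-(3-hydroxypropyl)-7-methoxy-1-benzofuran-3-carbaldehyde
Conditions: BCl3 (excess), pentamethylbenzene, CH2Cl2, −78 °C; MeOH quench
Reagents that add atoms: none
Why: Lewis acid debenzylation, in which BCl3 activates the benzyl ether oxygens and pentamethylbenzene traps the benzyl cations by Friedel–Crafts alkylation, so that at −78 °C the aryl methyl ethers, the aldehyde and the benzofuran should remain intact and methanol releases the catechol and the primary alcohol from boron.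

**Compound list**

1 | dihydroconiferyl alcohol, 4-(3-hydroxypropyl)-2-methoxyphenol | COc1cc(CCCO)ccc1O | starting material
2 | 3-(3-formyl-4-hydroxy-5-methoxyphenyl)propyl trifluoroacetate | COc1cc(CCCOC(=O)C(F)(F)F)cc(C=O)c1O | intermediate
3 | 2-hydroxy-5-(3-hydroxypropyl)-3-methoxybenzaldehyde | COc1cc(CCCO)cc(C=O)c1O | intermediate
4 | 3-(4-acetoxy-3-formyl-5-methoxyphenyl)propyl acetate | COc1cc(CCCOC(C)=O)cc(C=O)c1OC(C)=O | intermediate
5 | 3-[4-acetoxy-3-(2,2-dibromoethenyl)-5-methoxyphenyl]propyl acetate | COc1cc(CCCOC(C)=O)cc(C=C(Br)Br)c1OC(C)=O | intermediate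
6 | 3-[3-(2,2-dibromoethenyl)-4-hydroxy-5-methoxyphenyl]propyl acetate | COc1cc(CCCOC(C)=O)cc(C=C(Br)Br)c1O | intermediate
7 | 5-bromo-2-hydroxy-3-methoxybenzaldehyde | COc1cc(Br)cc(C=O)c1O | starting material
8 | 5-bromo-3-methoxybenzene-1,2-diol | COc1cc(Br)cc(O)c1O | intermediate
9 | 1,2-bis(benzyloxy)-5-bromo-3-methoxybenzene | COc1cc(Br)cc(OCc2ccccc2)c1OCc1ccccc1 | intermediate
10 | [3,4-bis(benzyloxy)-5-methoxyphenyl]lithium | [Li]c1cc(OC)c(OCc2ccccc2)c(OCc2ccccc2)c1 | intermediate
11 | [3,4-bis(benzyloxy)-5-methoxyphenyl]boronic acid | OB(O)c1cc(OC)c(OCc2ccccc2)c(OCc2ccccc2)c1 | intermediate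
12 | 3-(2-bromo-7-methoxy-1-benzofuran-5-yl)propyl acetate | CC(=O)OCCCc1cc(OC)c2oc(Br)cc2c1 | intermediate
13 | 3-[2-[3,4-bis(benzyloxy)-5-methoxyphenyl]-7-methoxy-1-benzofuran-5-yl]propyl acetate | COc1cc(CCCOC(C)=O)cc2cc(-c3cc(OC)c(OCc4ccccc4)c(OCc4ccccc4)c3)oc12 | intermediate
14 | 3-[2-[3,4-bis(benzyloxy)-5-methoxyphenyl]-3-formyl-7-methoxy-1-benzofuran-5-yl]propyl acetate | COc1cc(CCCOC(C)=O)cc2c(C=O)c(-c3cc(OC)c(OCc4ccccc4)c(OCc4ccccc4)c3)oc12 | intermediate
15 | 2-[3,4-bis(benzyloxy)-5-methoxyphenyl]-5-(3-hydroxypropyl)-7-methoxy-1-benzofuran-3-carbaldehyde | COc1cc(CCCO)cc2c(C=O)c(-c3cc(OC)c(OCc4ccccc4)c(OCc4ccccc4)c3)oc12 | intermediate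
16 | Mururin C | COc1cc(-c2oc3c(OC)cc(CCCO)cc3c2C=O)cc(O)c1O | target

**Step count**

Total: 11 steps. Longest linear sequence: 8 steps (steps 1–4 and 8–11); the ring B branch (steps 5–7) joins at step 8.

**Steps most likely to fail, with fallbacks**

Step 8. The dibromoalkene may lose HBr to a bromoalkyne or be reduced, palladium may enter before ring closure is complete and cause double arylation, the electron-rich boronic acid may protodeboronate, and the acetate may be hydrolysed by wet phosphate. The fallback forms the same two bonds at the alkyne oxidation level. It sets out from aldehyde 3 and uses bromide 9. Ohira–Bestmann homologation of 3 (dimethyl (1-diazo-2-oxopropyl)phosphonate, K2CO3, MeOH, rt) would give 2-ethynyl-4-(3-hydroxypropyl)-6-methoxyphenol F1. Copper-free Sonogashira coupling of F1 with 9 (PdCl2(MeCN)2, XPhos, Cs2CO3, MeCN, 80 °C) should give 2-{[3,4-bis(benzyloxy)-5-methoxyphenyl]ethynyl}-4-(3-hydroxypropyl)-6-methoxyphenol F2. On addition of CuI in the same flask F2 is expected to close by 5-endo-dig hydroalkoxylation to 3-[2-[3,4-bis(benzyloxy)-5-methoxyphenyl]-7-methoxy-1-benzofuran-5-yl]propan-1-ol F3. Acetylation of F3 (Ac2O, pyridine) returns to the route at 13.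

Step 11. BCl3 may also cleave the methyl ether next to the freed catechol, or the Lewis acid may degrade the push–pull aldehyde. The fallback removes the benzyl groups before the aldehyde exists; it sets out from 13. Hydrogenolysis (H2, Pd/C, EtOAc/MeOH, rt) should give 3-[2-(3,4-dihydroxy-5-methoxyphenyl)-7-methoxy-1-benzofuran-5-yl]propyl acetate F4. Acetylation (Ac2O, pyridine) gives 5-[5-(3-acetoxypropyl)-7-methoxy-1-benzofuran-2-yl]-3-methoxy-1,2-phenylene diacetate F5. Vilsmeier–Haack formylation (POCl3, DMF) at C3 gives 5-[5-(3-acetoxypropyl)-3-formyl-7-methoxy-1-benzofuran-2-yl]-3-methoxy-1,2-phenylene diacetate F6. One methanolysis of all three acetates (K2CO3, degassed MeOH, then dilute acid) comes back to the route at the target 16.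

Step 1. Duff formylation of a guaiacol can stall at low conversion or give tar, and release of the alcohol from its trifluoroacetate may be incomplete. The fallback attaches the side chain by cross-coupling to an aldehyde that is already in place. It sets out from 7 and bypasses 3. Acetylation of 7 (Ac2O, pyridine) would give 4-bromo-2-formyl-6-methoxyphenyl acetate F7. Zinc insertion into 3-bromopropyl acetate (Zn dust, LiCl, THF, 50 °C) provides (3-acetoxypropyl)zinc bromide F8. Negishi coupling of F7 with F8 (Pd(OAc)2, SPhos, THF, rt), which tolerates the aldehyde and both esters, returns to the route at diacetate 4.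

**Further compounds**

F1 | step 8 | 2-ethynyl-4-(3-hydroxypropyl)-6-methoxyphenol | COc1cc(CCCO)cc(C#C)c1O
F2 | step 8 | 2-{[3,4-bis(benzyloxy)-5-methoxyphenyl]ethynyl}-4-(3-hydroxypropyl)-6-methoxyphenol | COc1cc(CCCO)cc(C#Cc2cc(OC)c(OCc3ccccc3)c(OCc3ccccc3)c2)c1O
F3 | step 8 | 3-[2-[3,4-bis(benzyloxy)-5-methoxyphenyl]-7-methoxy-1-benzofuran-5-yl]propan-1-ol | COc1cc(CCCO)cc2cc(-c3cc(OC)c(OCc4ccccc4)c(OCc4ccccc4)c3)oc12
F4 | step 11 | 3-[2-(3,4-dihydroxy-5-methoxyphenyl)-7-methoxy-1-benzofuran-5-yl]propyl acetate | COc1cc(-c2cc3cc(CCCOC(C)=O)cc(OC)c3o2)cc(O)c1O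
F5 | step 11 | 5-[5-(3-acetoxypropyl)-7-methoxy-1-benzofuran-2-yl]-3-methoxy-1,2-phenylene diacetate | COc1cc(-c2cc3cc(CCCOC(C)=O)cc(OC)c3o2)cc(OC(C)=O)c1OC(C)=O
F6 | step 11 | 5-[5-(3-acetoxypropyl)-3-formyl-7-methoxy-1-benzofuran-2-yl]-3-methoxy-1,2-phenylene diacetate | COc1cc(-c2oc3c(OC)cc(CCCOC(C)=O)cc3c2C=O)cc(OC(C)=O)c1OC(C)=O
F7 | step 1 | 4-bromo-2-formyl-6-methoxyphenyl acetate | COc1cc(Br)cc(C=O)c1OC(C)=O
F8 | step 1 | (3-acetoxypropyl)zinc bromide | CC(=O)OCCC[Zn]Br
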